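**Assumption:** (+)-genipin (commercial, CAS 6902-77-8) is accepted as the starting material; it already contains the cis-fused cyclopenta[c]pyran and the C1/C5/C9 configuration of the target, so no ring is built.

**Numbering used:** iridoid numbering (C1 acetal carbon, O2, C3=C4, C5/C9 ring fusion, C6, C7, C8, C10 = CH2 on C8, C11 = carbon on C4). β = the face of H-5/H-9. Target = 1β-O-isovaleryl, 7β-OAc, 8α-OH, 10-CH2OH (β), i.e. (1S,4aS,6S,7R,7aS).

## Retrosynthetic overview

1. Target ⇐ 10-O-TBS ether. The C1 isovalerate comes from an anomeric silyl acetal (fluoride, then acylation); 7-OAc and 11-O-isovalerate come from acylations ordered by hydroxyl reactivity (primary allylic > hindered secondary >> tertiary).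
2. C11 CH2OH ⇐ DIBAL reduction of the C4 methyl ester, done only after all oxidation, because the ester deactivates the C3=C4 enol ether.
3. 7β-OH/8α-OH/10-OH ⇐ 8α,10-cyclic carbonate ⇐ 7β,8β-epoxide carrying a 10-O-Boc group (intramolecular 5-exo delivery of oxygen with inversion at C8) ⇐ C7=C8 of genipin.
4. Ring formation: none. Both rings and C1/C5/C9 come intact from genipin; only C7 and C8 are created.

## Route

**Step 1**
Reactants: 1 (+)-genipin; 2 di-tert-butyl dicarbonate
Product: 3, 10-O-Boc-genipin
Conditions: Boc2O (1.05 eq), DMAP (0.1 eq), Et3N, CH2Cl2, 0 °C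
Reagents that add atoms: Boc2O, CC(C)(C)OC(=O)OC(=O)OC(C)(C)C
Why: DMAP-catalysed O-acylation (carbonate formation) should favour the unhindered primary allylic 10-OH over the lactol OH; no stereocentre is touched.

**Step 2**
Reactants: 3; 4 tert-butyldimethylsilyl chloride
Product: 5, 1β-O-TBS-10-O-Boc-genipin
Conditions: TBSCl (1.5 eq), imidazole, DMAP (cat.), DMF, rt
Reagents that add atoms: TBSCl, CC(C)(C)[Si](C)(C)Cl
Why: Silylation of the only remaining OH traps the predominant 1β-lactol anomer with retention (O–Si bond formation) and locks C1 against ring opening.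

**Step 3**
Reactants: 5; 6 mCPBA
Product: 7, 7β,8β-epoxide of 5 (epoxide O on the H-5/H-9 face, C10 pushed α)
Conditions: mCPBA (1.3 eq), NaHCO3, CH2Cl2, 0 °C → rt
Reagents that add atoms: mCPBA, OOC(=O)c1cccc(Cl)c1 (one O)
Why: Prilezhaev epoxidation takes the trisubstituted C7=C8 (C3=C4 is a deactivated β-alkoxyacrylate) from the convex β face of the cis-fused bicycle, setting C7–O β.

**Step 4**
Reactants: 7
Product: 8, 7β-hydroxy-8α,10-cyclic carbonate (spiro-1,3-dioxolan-2-one at C8; 1β-OTBS; C4-CO2Me)
Conditions: BF3·OEt2 (1.1 eq), CH2Cl2, –78 → –40 °C; aq. NaHCO3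
Reagents that add atoms: none (isobutene is lost)
Why: Lewis-acid-promoted neighbouring-group opening of the epoxide by the Boc carbonyl oxygen (epoxy-carbonate cyclisation, the carbonate analogue of the urethane method) is 5-exo at the tertiary C8 with SN2 inversion, giving 8α-O, swinging C10 to β and releasing 7β-OH.

**Step 5**
Reactants: 8
Product: 9, 1β-O-TBS-7β,8α,10-triol methyl ester
Conditions: K2CO3 (0.3 eq), MeOH, –10 → 0 °C
Reagents that add atoms: none
Why: Methanolysis (transesterification) of the five-membered cyclic carbonate is much faster than attack on the vinylogous-carbonate methyl ester (degenerate in MeOH) or the silyl acetal, and breaks no bond to a stereocentre.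

**Step 6**
Reactants: 9; 4 TBSCl
Product: 10, 1β,10-bis-O-TBS-7β,8α-diol methyl ester
Conditions: TBSCl (1.1 eq), imidazole, CH2Cl2/DMF, 0 °C
Reagents that add atoms: TBSCl, CC(C)(C)[Si](C)(C)Cl
Why: Silylation selects the primary 10-OH over the hindered secondary 7-OH and the tertiary 8-OH.

**Step 7**
Reactants: 10
Product: 11, 1β,10-bis-O-TBS-7β,8α,11-triol (C4–CH2OH)
Conditions: DIBAL-H (5 eq), CH2Cl2, –78 → –40 °C; Rochelle salt work-up
Reagents that add atoms: none
Why: DIBAL 1,2-reduction of the β-alkoxyacrylate ester gives the allylic alcohol; the silyl acetal and silyl ether are inert and the free hydroxyls are carried as aluminium alkoxides.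

**Step 8**
Reactants: 11; 12 isovaleric anhydride
Product: 13, 11-O-isovalerate of 11
Conditions: (iBuCO)2O (1.1 eq), Et3N, DMAP (5 mol%), CH2Cl2, –40 °C
Reagents that add atoms: isovaleric anhydride, CC(C)CC(=O)OC(=O)CC(C)C
Why: DMAP-catalysed acylation at low temperature picks the unhindered primary allylic 11-OH over the neopentyl-type secondary 7-OH and the tertiary 8-OH.

**Step 9**
Reactants: 13; 14 acetic anhydride
Product: 15, 7β-O-acetyl-11-O-isovaleryl-1β,10-bis-O-TBS compound
Conditions: Ac2O (3 eq), pyridine, DMAP (0.2 eq), CH2Cl2, 0 °C → rt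
Reagents that add atoms: acetic anhydride, CC(=O)OC(C)=O
Why: Acetylation of the only acylable hydroxyl (secondary 7β-OH) proceeds with retention, while the tertiary 8-OH is inert under these conditions.

**Step 10**
Reactants: 15; 12 isovaleric anhydride
Product: 16, 10-O-TBS derivative of the target
Conditions: (iBuCO)2O (3 eq), then TBAF (1.1 eq) added last, THF, –20 → 0 °C
Reagents that add atoms: isovaleric anhydride, CC(C)CC(=O)OC(=O)CC(C)C
Why: Fluoride cleaves the anomeric silyl acetal far faster than the neopentyl primary TBS ether, and the lactol alkoxide is acylated in situ without breaking the C1–O bond, giving the 1β acylal (H-1/H-9 trans, as in natural valepotriates).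

**Step 11**
Reactants: 16
Product: 17, the target
Conditions: HF·pyridine, pyridine, THF, 0 °C → rt; pH 7 buffer work-up
Reagents that add atoms: none
Why: Buffered fluoride desilylation frees the primary 10-OH under mildly acidic conditions that avoid base-induced 7→10 acetyl migration and leave the esters, acylal and enol ether intact.

## Compound list

1 | (+)-Genipin, methyl (1R,4aS,7aS)-1-hydroxy-7-(hydroxymethyl)-1,4a,5,7a-tetrahydrocyclopenta[c]pyran-4-carboxylate | OCC1=CC[C@@H]2C(C(=O)OC)=CO[C@@H](O)[C@@H]21 | starting material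
2 | Di-tert-butyl dicarbonate | CC(C)(C)OC(=O)OC(=O)OC(C)(C)C | starting material
3 | 10-O-Boc-genipin | CC(C)(C)OC(=O)OCC1=CC[C@@H]2C(C(=O)OC)=CO[C@@H](O)[C@@H]21 | intermediate
4 | tert-Butyldimethylsilyl chloride | CC(C)(C)[Si](C)(C)Cl | starting material
5 | 1β-O-TBS-10-O-Boc-genipin | CC(C)(C)OC(=O)OCC1=CC[C@@H]2C(C(=O)OC)=CO[C@@H](O[Si](C)(C)C(C)(C)C)[C@@H]21 | intermediate
6 | meta-Chloroperoxybenzoic acid | OOC(=O)c1cccc(Cl)c1 | starting material
7 | 7β,8β-Epoxy-1β-O-TBS-10-O-Boc-7,8-dihydrogenipin | O1[C@H]2C[C@@H]3C(C(=O)OC)=CO[C@@H](O[Si](C)(C)C(C)(C)C)[C@@H]3[C@]21COC(=O)OC(C)(C)C | intermediate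
8 | 7β-Hydroxy-8α,10-(cyclic carbonate)-1β-O-TBS methyl ester | O[C@H]1C[C@@H]2C(C(=O)OC)=CO[C@@H](O[Si](C)(C)C(C)(C)C)[C@@H]2[C@@]1(OC(=O)O3)C3 | intermediate
9 | 1β-O-TBS-7β,8α,10-triol methyl ester | O[C@H]1C[C@@H]2C(C(=O)OC)=CO[C@@H](O[Si](C)(C)C(C)(C)C)[C@@H]2[C@@]1(O)CO | intermediate
10 | 1β,10-Bis-O-TBS-7β,8α-diol methyl ester | O[C@H]1C[C@@H]2C(C(=O)OC)=CO[C@@H](O[Si](C)(C)C(C)(C)C)[C@@H]2[C@@]1(O)CO[Si](C)(C)C(C)(C)C | intermediate
11 | 1β,10-Bis-O-TBS-7β,8α,11-triol | O[C@H]1C[C@@H]2C(CO)=CO[C@@H](O[Si](C)(C)C(C)(C)C)[C@@H]2[C@@]1(O)CO[Si](C)(C)C(C)(C)C | intermediate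
12 | Isovaleric (3-methylbutanoic) anhydride | CC(C)CC(=O)OC(=O)CC(C)C | starting material
13 | 11-O-Isovaleryl-1β,10-bis-O-TBS-7β,8α-diol | O[C@H]1C[C@@H]2C(COC(=O)CC(C)C)=CO[C@@H](O[Si](C)(C)C(C)(C)C)[C@@H]2[C@@]1(O)CO[Si](C)(C)C(C)(C)C | intermediate
14 | Acetic anhydride | CC(=O)OC(C)=O | starting material
15 | 7β-O-Acetyl-11-O-isovaleryl-1β,10-bis-O-TBS-8α-ol | CC(=O)O[C@H]1C[C@@H]2C(COC(=O)CC(C)C)=CO[C@@H](O[Si](C)(C)C(C)(C)C)[C@@H]2[C@@]1(O)CO[Si](C)(C)C(C)(C)C | intermediate
16 | 10-O-TBS derivative of the target | CC(=O)O[C@H]1C[C@@H]2C(COC(=O)CC(C)C)=CO[C@@H](OC(=O)CC(C)C)[C@@H]2[C@@]1(O)CO[Si](C)(C)C(C)(C)C | intermediate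
17 | Target, (1S,4aS,6S,7R,7aS) | CC(=O)O[C@H]1C[C@@H]2C(COC(=O)CC(C)C)=CO[C@@H](OC(=O)CC(C)C)[C@@H]2[C@@]1(O)CO | target

## Summary

**Total steps:** 11. **Longest linear sequence:** 11 (fully linear from genipin).

**Three steps most likely to fail, with fallbacks:**

1. **Step 4 (BF3 epoxy-carbonate cyclisation).** Risks are Meinwald/semipinacol rearrangement of the epoxide or loss of the anomeric TBS group. Fallback: drop the Lewis-acid/tether tactic and run a base-mediated Payne rearrangement–opening on the free 2,3-epoxy alcohol. O-10 itself inverts C8 to give the 8α,10-epoxide, and hydroxide (or CsOAc) then opens the primary carbon, reaching triol 9 with the same C7/C8 configuration.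

2. **Step 7 (DIBAL reduction with free hydroxyls, acid-sensitive product).** Fallback: move the reduction to the start. Reduce 1,10-bis-silyl genipin, then re-oxidise with MnO2 to the 4-formyl enol ether, which deactivates C3=C4 as the ester does. Carry the aldehyde through the oxidation and acylation steps and reduce it last under Luche conditions (NaBH4/CeCl3), which tolerate the esters, then isovalerylate 11-OH.

3. **Step 10 (anomeric silyl → acyl exchange).** Risks are lactol ring opening, a C1 anomer mixture, or loss of the 10-O-TBS group. Fallback: avoid a free reduced lactol by reductive acylation. Remove the C1 silyl group while the stabilising ester is still present, mask 7-OH as a TES ether, and reduce with DIBAL. Quench the C1 and C11 aluminium alkoxides in situ at –78 °C with isovaleric anhydride/pyridine/DMAP to install both isovalerates at once, then exchange 7-O-TES for acetate.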